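**Plan**

The target is a benzophenone in which a carbonyl joins ring A (2-hydroxy-4,6-dimethoxyphenyl) to C5 of a 7-hydroxy-2,2-dimethyl-2H-chromene (benzo ring B, pyran ring C).
The retrosynthesis first cuts O1–C2 of ring C, giving an E-configured tertiary allylic alcohol on C4a with MOM-protected phenols, and then cuts C5–C(=O) and C4a–C4 in one operation.
The enabling feature is that C5 (aroyl) and C4a (C4 of ring C) are neighbouring carbon-substituted atoms of ring B, while the other neighbour of C4a, C8a, carries oxygen. An iodide on C4a therefore has one ortho site blocked by the C8a oxygen and one free ortho C–H at C5, the pattern that a Pd/norbornene ortho-acylation with ipso-Heck termination requires.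
In the forward direction the ring B iodide (2 steps from resorcinol) and the ring A anhydride (3 steps from 2-hydroxy-4,6-dimethoxybenzaldehyde) are joined with 2-methylbut-3-en-2-ol in a three-component coupling. Acid then removes the MOM groups and closes ring C, the only ring formed in the route.
The target has no stereocentre. The E-alkene of the coupling product arises from syn β-hydride elimination and becomes the ring alkene when ring C closes.

Key step: step 6

Remark on the chemistry: methoxymethyl (MOM) ethers mask the three phenols that must stay silent in the coupling, because they tolerate carbonate base at 100 °C and are removed together by acid. Methanol, the solvent of the last step, is assumed to carry the methoxymethyl groups away as dimethoxymethane.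

**Route**

Step 1
Reactants: 1 resorcinol (benzene-1,3-diol)
Product: 2 4-iodobenzene-1,3-diol
Conditions: ICl (1.0 equiv), Et2O, 0 °C to rt
Reagents that add atoms: iodine monochloride, ClI
Why: Electrophilic aromatic iodination with one equivalent of ICl in ether should go mainly to C4, which is para to one hydroxyl and ortho to the other and less hindered than C2 between the two hydroxyls.

Step 2
Reactants: 2 4-iodobenzene-1,3-diol
Product: 3 1-iodo-2,4-bis(methoxymethoxy)benzene
Conditions: MOMCl (2.5 equiv), i-Pr2NEt (3 equiv), CH2Cl2, 0 °C to rt
Reagents that add atoms: chloromethyl methyl ether (MOMCl), COCCl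
Why: O-alkylation of both phenols with the reactive chloromethyl ether under amine base (MOM protection) is routine and gives acetals that withstand the carbonate base and heat of step 6.

Step 3
Reactants: 4 2-hydroxy-4,6-dimethoxybenzaldehyde
Product: 5 2,4-dimethoxy-6-(methoxymethoxy)benzaldehyde
Conditions: MOMCl (1.5 equiv), i-Pr2NEt (2 equiv), CH2Cl2, 0 °C to reflux
Reagents that add atoms: chloromethyl methyl ether (MOMCl), COCCl
Why: MOM protection by O-alkylation of the hydrogen-bonded phenol masks the one nucleophile of ring A that would otherwise be acylated once the acid is activated.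

Step 4
Reactants: 5 2,4-dimethoxy-6-(methoxymethoxy)benzaldehyde
Product: 6 2,4-dimethoxy-6-(methoxymethoxy)benzoic acid
Conditions: NaClO2, NaH2PO4, 2-methylbut-2-ene (10 equiv), t-BuOH/THF/H2O, 0 °C to rt; work-up at pH 4
Reagents that add atoms: sodium chlorite (NaClO2), [Na+].[O-]Cl=O
Why: The Pinnick oxidation (chlorous acid adds to the aldehyde and the adduct fragments to the acid) tolerates the MOM acetal at about pH 4, and the large excess of 2-methylbut-2-ene should remove hypochlorous acid before it chlorinates the electron-rich ring.

Step 5
Reactants: 6 2,4-dimethoxy-6-(methoxymethoxy)benzoic acid (two molecules are consumed per molecule of anhydride)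
Product: 7 2,4-dimethoxy-6-(methoxymethoxy)benzoic anhydride
Conditions: DCC (0.5 equiv relative to 6), CH2Cl2, 0 °C to rt; filtration of the urea
Reagents that add atoms: second molecule of acid 6, 2,4-dimethoxy-6-(methoxymethoxy)benzoic acid, COCOc1cc(OC)cc(OC)c1C(=O)O
Why: In this carbodiimide dehydration one molecule of 6 adds to DCC to give an O-acylisourea and the carboxylate of a second molecule of 6 attacks it, so two molecules of acid and one of DCC should give the symmetric anhydride and the urea under neutral conditions that leave the MOM acetals untouched.

Step 6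
Reactants: 3 1-iodo-2,4-bis(methoxymethoxy)benzene; 7 2,4-dimethoxy-6-(methoxymethoxy)benzoic anhydride; 8 2-methylbut-3-en-2-ol
Product: 9 [2-[(E)-3-hydroxy-3-methylbut-1-enyl]-3,5-bis(methoxymethoxy)phenyl][2,4-dimethoxy-6-(methoxymethoxy)phenyl]methanone
Conditions: Pd(OAc)2 (10 mol %), tri(2-furyl)phosphine (25 mol %), norbornene (1.5 equiv), Cs2CO3 (3 equiv), 7 (1.5 equiv), 8 (2 equiv), toluene, 100 °C
Reagents that add atoms: none
Why: Zerovalent palladium formed from Pd(OAc)2 and the phosphine inserts into the C–I bond of 3, norbornene inserts into the aryl–palladium bond, and base-assisted C–H palladation at the one free ortho carbon (the future C5) gives the five-membered aryl–norbornyl palladacycle of divalent palladium. Anhydride 7 adds oxidatively to this palladacycle to give a tetravalent palladium acyl species, reductive elimination forms the C5–C(=O) bond, and because the arene then carries two ortho substituents, β-carbon elimination expels norbornene and leaves an arylpalladium species at the ipso carbon (the future C4a). That species adds across the terminal alkene of 8 with the aryl group going to CH2, and syn β-hydride elimination, possible only toward the benzylic carbon because the carbinol carbon bears no hydrogen, forms the C4a–C4 bond as the E-alkene. The closest known reaction type is the Catellani ortho-acylation of aryl iodides with carboxylic anhydrides terminated by an ipso-Heck reaction, of which the doubly ortho-substituted aroyl donor and the tertiary allylic alcohol are new members of known reactant classes. No ring is closed and no stereocentre is created, and the only stereochemical element, the E-alkene, follows from the syn elimination. The step needs site selectivity (one acylation at C5, alkenylation at C4a) and C-acylation in preference to O-acylation of 8; these should be secured by the position of the iodine, by the methoxymethoxy group that blocks the second ortho site, and by the bulk of the anhydride, which should not acylate a tertiary alcohol.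

Step 7
Reactants: 9 [2-[(E)-3-hydroxy-3-methylbut-1-enyl]-3,5-bis(methoxymethoxy)phenyl][2,4-dimethoxy-6-(methoxymethoxy)phenyl]methanone
Product: 11 (2-hydroxy-4,6-dimethoxyphenyl)(7-hydroxy-2,2-dimethyl-2H-chromen-5-yl)methanone, via MOM-free tetraol 10 (not isolated)
Conditions: 2 M aq HCl/MeOH (1:5), 50 °C
Reagents that add atoms: none
Why: Acid-catalysed acetal solvolysis frees the three phenols, after which ionization of the tertiary allylic alcohol gives an allyl cation stabilized by the ortho and para oxygen atoms of ring B (an ortho-quinone methide-type species in which the E geometry is no longer fixed), and the C8a phenol captures its tertiary end in a cyclodehydration that closes the six-membered ring C as the 2,2-dimethyl-2H-chromene.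

**Compound list**

1 | resorcinol (benzene-1,3-diol) | Oc1cccc(O)c1 | starting material
2 | 4-iodobenzene-1,3-diol | Oc1ccc(I)c(O)c1 | intermediate
3 | 1-iodo-2,4-bis(methoxymethoxy)benzene | COCOc1ccc(I)c(OCOC)c1 | intermediate
4 | 2-hydroxy-4,6-dimethoxybenzaldehyde | COc1cc(O)c(C=O)c(OC)c1 | starting material
5 | 2,4-dimethoxy-6-(methoxymethoxy)benzaldehyde | COCOc1cc(OC)cc(OC)c1C=O | intermediate
6 | 2,4-dimethoxy-6-(methoxymethoxy)benzoic acid | COCOc1cc(OC)cc(OC)c1C(=O)O | intermediate
7 | 2,4-dimethoxy-6-(methoxymethoxy)benzoic anhydride | COCOc1cc(OC)cc(OC)c1C(=O)OC(=O)c1c(OC)cc(OC)cc1OCOC | intermediate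
8 | 2-methylbut-3-en-2-ol | CC(C)(O)C=C | starting material
9 | [2-[(E)-3-hydroxy-3-methylbut-1-enyl]-3,5-bis(methoxymethoxy)phenyl][2,4-dimethoxy-6-(methoxymethoxy)phenyl]methanone | COCOc1cc(OC)cc(OC)c1C(=O)c1cc(OCOC)cc(OCOC)c1/C=C/C(C)(C)O | intermediate
10 | (2-hydroxy-4,6-dimethoxyphenyl)[3,5-dihydroxy-2-[(E)-3-hydroxy-3-methylbut-1-enyl]phenyl]methanone (MOM-free tetraol, not isolated) | COc1cc(O)c(C(=O)c2cc(O)cc(O)c2/C=C/C(C)(C)O)c(OC)c1 | intermediate
11 | (2-hydroxy-4,6-dimethoxyphenyl)(7-hydroxy-2,2-dimethyl-2H-chromen-5-yl)methanone | COc1cc(O)c(C(=O)c2cc(O)cc3c2C=CC(C)(C)O3)c(OC)c1 | target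

**Step count and risks**

Total step count: 7. Longest linear sequence: 5 steps (steps 3, 4, 5, 6, 7, from 4 to 11); the iodide branch (steps 1 and 2) joins at step 6.

Steps most likely to fail:

1. Step 6. Oxidative addition of the bulky, electron-rich anhydride to the palladacycle may be slower than the palladacycle's own exits: reductive elimination to a norbornane-fused benzocyclobutene, or norbornene loss followed by a plain Heck reaction at the ipso carbon without acylation. The unactivated alkene may also insert sluggishly at the doubly ortho-substituted arylpalladium species. Fallback, setting out from aldehyde 5 and returning at 9, by stepwise known chemistry: commercial 5-bromobenzene-1,3-diol is protected with MOMCl/i-Pr2NEt to give 1-bromo-3,5-bis(methoxymethoxy)benzene F1. N-Iodosuccinimide in MeCN should iodinate the position ortho to one and para to the other acetal oxygen, giving 1-bromo-2-iodo-3,5-bis(methoxymethoxy)benzene F2. A Heck reaction at the more reactive C–I bond with 8 (Pd(OAc)2, n-Bu4NCl, NaHCO3, DMF, 70 °C) should give (E)-4-[2-bromo-4,6-bis(methoxymethoxy)phenyl]-2-methylbut-3-en-2-ol F3. With n-BuLi (2.2 equiv, THF, −78 °C) the alkoxide forms and bromine is exchanged for lithium, and addition of the aryllithium to 5 should give the racemic carbinol (E)-4-[2-[[2,4-dimethoxy-6-(methoxymethoxy)phenyl](hydroxy)methyl]-4,6-bis(methoxymethoxy)phenyl]-2-methylbut-3-en-2-ol F4. MnO2 in CH2Cl2 should oxidize only the doubly benzylic secondary alcohol and so deliver 9.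

2. Step 7. Ring closure from the E-configured allyl cation may lag behind its capture by solvent or by another molecule, and protonation of the electron-rich chromene double bond may lead to addition or oligomerization during the time needed to cleave the two ring B acetals. Fallback, setting out from 9 and returning at 11, forms the ring at the chroman level and introduces the double bond last: hydrogenation of the alkene (H2, Pd/C, EtOAc, rt) should give [2-(3-hydroxy-3-methylbutyl)-3,5-bis(methoxymethoxy)phenyl][2,4-dimethoxy-6-(methoxymethoxy)phenyl]methanone F5. Methanolic HCl removes the MOM groups to give (2-hydroxy-4,6-dimethoxyphenyl)[3,5-dihydroxy-2-(3-hydroxy-3-methylbutyl)phenyl]methanone F6. After solvent exchange, p-TsOH·H2O in toluene at 90 °C should close the acid-stable chroman through the tertiary cation, giving (2-hydroxy-4,6-dimethoxyphenyl)(7-hydroxy-2,2-dimethyl-3,4-dihydro-2H-chromen-5-yl)methanone F7. DDQ in refluxing 1,4-dioxane should then dehydrogenate C3–C4 by hydride abstraction at C4, which is activated by the para hydroxyl and the ring oxygen, to give 11.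

3. Step 5. The O-acylisourea of the hindered acid may rearrange to the unreactive N-acylurea faster than the second, equally hindered carboxylate attacks it. Fallback, setting out from acid 6 and returning at 9, changes the acyl donor class: 6 is treated under neutral conditions with 1-chloro-N,N,2-trimethylprop-1-en-1-amine (CH2Cl2, 0 °C) to give 2,4-dimethoxy-6-(methoxymethoxy)benzoyl chloride F8, which is used at once. F8 then replaces the anhydride in the Pd/norbornene coupling with 3 and 8 under the conditions of step 6; acyl chlorides are established donors for this ortho-acylation.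

**Further compounds**

F1 | step 6 | 1-bromo-3,5-bis(methoxymethoxy)benzene | COCOc1cc(Br)cc(OCOC)c1
F2 | step 6 | 1-bromo-2-iodo-3,5-bis(methoxymethoxy)benzene | COCOc1cc(Br)c(I)c(OCOC)c1
F3 | step 6 | (E)-4-[2-bromo-4,6-bis(methoxymethoxy)phenyl]-2-methylbut-3-en-2-ol | COCOc1cc(Br)c(/C=C/C(C)(C)O)c(OCOC)c1
F4 | step 6 | racemic (E)-4-[2-[[2,4-dimethoxy-6-(methoxymethoxy)phenyl](hydroxy)methyl]-4,6-bis(methoxymethoxy)phenyl]-2-methylbut-3-en-2-ol | COCOc1cc(OC)cc(OC)c1C(O)c1cc(OCOC)cc(OCOC)c1/C=C/C(C)(C)O
F5 | step 7 | [2-(3-hydroxy-3-methylbutyl)-3,5-bis(methoxymethoxy)phenyl][2,4-dimethoxy-6-(methoxymethoxy)phenyl]methanone | COCOc1cc(OC)cc(OC)c1C(=O)c1cc(OCOC)cc(OCOC)c1CCC(C)(C)O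
F6 | step 7 | (2-hydroxy-4,6-dimethoxyphenyl)[3,5-dihydroxy-2-(3-hydroxy-3-methylbutyl)phenyl]methanone | COc1cc(O)c(C(=O)c2cc(O)cc(O)c2CCC(C)(C)O)c(OC)c1
F7 | step 7 | (2-hydroxy-4,6-dimethoxyphenyl)(7-hydroxy-2,2-dimethyl-3,4-dihydro-2H-chromen-5-yl)methanone | COc1cc(O)c(C(=O)c2cc(O)cc3c2CCC(C)(C)O3)c(OC)c1
F8 | step 5 | 2,4-dimethoxy-6-(methoxymethoxy)benzoyl chloride | COCOc1cc(OC)cc(OC)c1C(Cl)=O
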